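**Retrosynthetic overview**
- Labels: cyclopentane C1'–C5' (C1' quaternary and bonded to ring A, C2' gem-dimethyl, C3' CHBr); the bicycle is numbered as naphthalen-2(1H)-one, ring A = C1–C4, C4a, C8a and ring B = C4a, C5–C8, C8a.
- Feature: vicinal quaternary C1'/C2' next to heteroatom-bearing C3' is the pattern of a dichloroketene–methallyl ether [2+2] adduct enlarged by one CH2 (C4') between the carbonyl carbon (C3') and C5'. The chlorines then become the C2' methyls and the carbonyl becomes C3'–Br.
- Target ⇐ trans-diaxial hydrolysis of a 4a,5-epoxide ⇐ dienone ⇐ aldol condensation (C3=C4, closes ring A) ⇐ C2–C3 bond by acylation of the C1'-CH2Li reagent with a ring B δ-lactone.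
- Ring B lactone ⇐ 2-methylcyclohexane-1,3-dione: oxazaborolidine desymmetrisation sets C8a, a hydroxymethyl coupling adds C4, and C8–Br comes from hydrogenation of a vinyl bromide in the conformationally locked bicycle.
- Ring order: cyclobutane → cyclopentane (fragment 1); ring B (bought) → δ-lactone (fragment 2); ring A last.

Key step: step 5

Remark: diazomethane (8) is used as a freshly distilled ether solution from commercial N-methyl-N-nitroso-p-toluenesulfonamide and KOH and is counted as a starting material; the C1' hydroxymethyl is carried as its tert-butyldiphenylsilyl ether, because a benzyl ether oxygen could attack activated C3' from the rear during bromination.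

**Fragment 1 (cyclopentane)**

Step 1
Reactants: 1 2-methylprop-2-en-1-ol
Product: 2 tert-butyl[(2-methylprop-2-en-1-yl)oxy]diphenylsilane
Conditions: TBDPSCl, imidazole, DMF, 0 → 25 °C
Reagents that add atoms: tert-butyl(chloro)diphenylsilane, CC(C)(C)[Si](Cl)(c1ccccc1)c1ccccc1
Why: Imidazole-promoted O-silylation of the primary alcohol gives an ether that should survive zinc/acid chloride, diazomethane, cuprate, borane and phosphonium chemistry and whose oxygen is a poor neighbouring group.

Step 2
Reactants: 2 tert-butyl[(2-methylprop-2-en-1-yl)oxy]diphenylsilane; 3 trichloroacetyl chloride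
Product: 5 rac-3-({[tert-butyl(diphenyl)silyl]oxy}methyl)-2,2-dichloro-3-methylcyclobutan-1-one, via dichloroketene 4 (not isolated)
Conditions: Zn–Cu couple, DME, Et2O, 25 °C → reflux
Reagents that add atoms: trichloroacetyl chloride (compound 3), ClC(Cl)(Cl)C(Cl)=O
Why: Zinc dechlorination generates dichloroketene, whose thermal [2+2] cycloaddition with the 1,1-disubstituted alkene joins the ketene carbonyl carbon to the terminal CH2 and CCl2 to the more substituted carbon, giving the racemic 2,2-dichloro-3,3-disubstituted cyclobutanone.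

Step 3
Reactants: 5 rac-3-({[tert-butyl(diphenyl)silyl]oxy}methyl)-2,2-dichloro-3-methylcyclobutan-1-one
Product: 6 (1R,3R)-3-({[tert-butyl(diphenyl)silyl]oxy}methyl)-2,2-dichloro-3-methylcyclobutan-1-ol (OH cis to CH2OSi)
Conditions: (S)-2-methyl-CBS-oxazaborolidine (0.2 equiv), catecholborane, toluene, −78 °C; SiO2 chromatography
Reagents that add atoms: none
Why: In this Corey–Bakshi–Shibata reduction the catalyst reads CCl2 as the large and CH2 as the small flank and should give the (1R)-carbinol from both enantiomers of 5, so the two antipodes become cis and trans diastereomers that are separated on silica, the cis isomer carrying the (3R) quaternary centre.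

Step 4
Reactants: 6 (1R,3R)-3-({[tert-butyl(diphenyl)silyl]oxy}methyl)-2,2-dichloro-3-methylcyclobutan-1-ol
Product: 7 (3R)-3-({[tert-butyl(diphenyl)silyl]oxy}methyl)-2,2-dichloro-3-methylcyclobutan-1-one
Conditions: Dess–Martin periodinane, NaHCO3, CH2Cl2, 25 °C
Reagents that add atoms: none
Why: Dess–Martin oxidation returns the ketone under non-basic conditions, so the base-sensitive α,α-dichlorocyclobutanone is not cleaved and the untouched quaternary centre is now a single enantiomer.

Step 5
Reactants: 7 (3R)-3-({[tert-butyl(diphenyl)silyl]oxy}methyl)-2,2-dichloro-3-methylcyclobutan-1-one; 8 diazomethane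
Product: 9 (3R)-3-({[tert-butyl(diphenyl)silyl]oxy}methyl)-2,2-dichloro-3-methylcyclopentan-1-one
Conditions: CH2N2 (1.3 equiv), Et2O, MeOH (cat.), 0 → 20 °C
Reagents that add atoms: diazomethane (compound 8), C=[N+]=[N-]
Why: The diazomethane carbon adds to the strained, chlorine-activated carbonyl to give a diazonium alkoxide, and the ring CH2 (C5') then shifts to the new carbon as N2 leaves, so C3'–C4' forms in the addition and C4'–C5' in the 1,2-shift. The closest known reaction type is the Tiffeneau–Demjanov-type diazomethane homologation of α,α-dichlorocyclobutanones to α,α-dichlorocyclopentanones. The cyclopentane is not closed by cyclisation but arises by ring enlargement of the four-membered ring through a 1,2-alkyl shift driven by strain relief. No stereocentre is created, and C1' lies outside the bonds made and broken and keeps the configuration fixed in 7. The step needs migration of CH2 in preference to CCl2, which the poor migratory aptitude of the electron-poor chlorinated carbon secures, and a single insertion, which follows from the lower strain and electrophilicity of the cyclopentanone together with a small excess of reagent at low temperature.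

Step 6
Reactants: 9 (3R)-3-({[tert-butyl(diphenyl)silyl]oxy}methyl)-2,2-dichloro-3-methylcyclopentan-1-one
Product: 11 (3S)-3-({[tert-butyl(diphenyl)silyl]oxy}methyl)-2,2,3-trimethylcyclopentan-1-one, via lithium enolate 10 (not isolated)
Conditions: Me2CuLi (4 equiv), Et2O, −45 °C; then MeI, HMPA, −45 → 25 °C
Reagents that add atoms: lithium dimethylcuprate, [Li+].C[Cu-]C; iodomethane, CI
Why: In this known reductive gem-dimethylation of α,α-dichlorocyclopentanones the Gilman cuprate exchanges the first chlorine for metal, replaces the second by methyl, and the resulting α-methyl enolate 10 is C-methylated by iodomethane, so both methyls enter only at the former CCl2 carbon (C2').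

Step 7
Reactants: 11 (3S)-3-({[tert-butyl(diphenyl)silyl]oxy}methyl)-2,2,3-trimethylcyclopentan-1-one
Product: 12 (1S,3S)-3-({[tert-butyl(diphenyl)silyl]oxy}methyl)-2,2,3-trimethylcyclopentan-1-ol (OH trans to CH2OSi)
Conditions: (R)-2-methyl-CBS-oxazaborolidine (0.2 equiv), BH3·SMe2, THF, 0 °C
Reagents that add atoms: none
Why: Corey–Bakshi–Shibata reduction with quaternary C2' as the large and C4'H2 as the small flank should set the (S)-carbinol at C3' under catalyst control, overriding the weak bias of the remote C1' substituents.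

Step 8
Reactants: 12 (1S,3S)-3-({[tert-butyl(diphenyl)silyl]oxy}methyl)-2,2,3-trimethylcyclopentan-1-ol
Product: 13 tert-butyl{[(1S,3R)-3-bromo-1,2,2-trimethylcyclopentyl]methoxy}diphenylsilane (Br cis to CH2OSi)
Conditions: CBr4, PPh3, 2,6-lutidine, toluene, 0 → 70 °C
Reagents that add atoms: tetrabromomethane, BrC(Br)(Br)Br
Why: In this Appel reaction bromide displaces the alkoxyphosphonium group with SN2 inversion at C3', which places bromine cis to the C1' arm as in the target, while the non-polar medium disfavours ionisation and the shielded silyl ether oxygen does not take part.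

Step 9
Reactants: 13 tert-butyl{[(1S,3R)-3-bromo-1,2,2-trimethylcyclopentyl]methoxy}diphenylsilane
Product: 14 [(1S,3R)-3-bromo-1,2,2-trimethylcyclopentyl]methanol
Conditions: HF·pyridine, THF, 0 → 25 °C
Reagents that add atoms: none
Why: Acidic fluoride cleavage of the Si–O bond frees the primary alcohol without a base that could eliminate HBr, and the cis alcohol cannot displace the bromide because rear-side attack is geometrically impossible.

Step 10
Reactants: 14 [(1S,3R)-3-bromo-1,2,2-trimethylcyclopentyl]methanol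
Product: 15 (1S,3R)-3-bromo-1-(iodomethyl)-1,2,2-trimethylcyclopentane
Conditions: I2, PPh3, imidazole, toluene, 90 °C
Reagents that add atoms: iodine, II
Why: Garegg–Samuelsson (Appel-type) iodination converts the primary neopentyl alcohol through its alkoxyphosphonium salt on heating, and the hindered secondary bromide should be inert to iodide.

**Fragment 2 (ring B lactone)**

Step 11
Reactants: 16 2-methylcyclohexane-1,3-dione
Product: 17 methyl 2-(1-methyl-2,6-dioxocyclohexyl)acetate
Conditions: BrCH2CO2Me, K2CO3, NaI (cat.), acetone, reflux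
Reagents that add atoms: methyl bromoacetate, COC(=O)CBr
Why: C-alkylation of the stabilised dione enolate by the reactive α-halo ester creates the prochiral quaternary carbon (future C8a) carrying the C1–C2 arm.

Step 12
Reactants: 17 methyl 2-(1-methyl-2,6-dioxocyclohexyl)acetate
Product: 18 methyl 2-[(1R,2R)-2-hydroxy-1-methyl-6-oxocyclohexyl]acetate (OH cis to CH2CO2Me)
Conditions: (S)-2-methyl-CBS-oxazaborolidine (0.3 equiv), catecholborane (1.0 equiv), toluene, −78 → −40 °C; chromatography
Reagents that add atoms: none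
Why: In this desymmetrising Corey–Bakshi–Shibata reduction the catalyst fixes the (R)-carbinol and the substrate should make it choose the carbonyl whose allowed face lies anti to the larger CH2CO2Me group, which sets C8a; the minor diastereomer is removed on silica.

Step 13
Reactants: 18 methyl 2-[(1R,2R)-2-hydroxy-1-methyl-6-oxocyclohexyl]acetate
Product: 19 methyl 2-[(1R,2R)-2-{[tert-butyl(dimethyl)silyl]oxy}-1-methyl-6-oxocyclohexyl]acetate
Conditions: TBSOTf, 2,6-lutidine, CH2Cl2, −78 → 0 °C (on freshly isolated 18)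
Reagents that add atoms: tert-butyldimethylsilyl triflate, CC(C)(C)[Si](C)(C)OS(=O)(=O)C(F)(F)F
Why: Prompt silylation of the hindered secondary alcohol blocks γ-lactonisation onto the cis ester arm and retro-aldol cleavage in the base steps that follow.

Step 14
Reactants: 19 methyl 2-[(1R,2R)-2-{[tert-butyl(dimethyl)silyl]oxy}-1-methyl-6-oxocyclohexyl]acetate
Product: 20 methyl 2-[(1R,6R)-6-{[tert-butyl(dimethyl)silyl]oxy}-1,3-dimethyl-2-oxocyclohexyl]acetate (both C3 epimers)
Conditions: LiN(i-Pr)2 (1.05 equiv), THF, −78 °C; then MeI, −78 → −20 °C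
Reagents that add atoms: iodomethane, CI
Why: Kinetic enolate alkylation occurs at the only enolisable α-carbon of the ketone (future C5), which is more acidic than the ester CH2, and the new centre need not be controlled because it becomes sp2 in the next step.

Step 15
Reactants: 20 methyl 2-[(1R,6R)-6-{[tert-butyl(dimethyl)silyl]oxy}-1,3-dimethyl-2-oxocyclohexyl]acetate
Product: 21 methyl 2-[(1R,6R)-6-{[tert-butyl(dimethyl)silyl]oxy}-1,3-dimethyl-2-{[(trifluoromethyl)sulfonyl]oxy}cyclohex-2-en-1-yl]acetate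
Conditions: KN(SiMe3)2, PhNTf2, THF, −78 → −30 °C
Reagents that add atoms: N-phenylbis(trifluoromethanesulfonimide), O=S(=O)(N(c1ccccc1)S(=O)(=O)C(F)(F)F)C(F)(F)F
Why: Enol triflate formation can occur only toward the methyl-bearing carbon because the other α-carbon is quaternary, which fixes the tetrasubstituted C4a=C5 alkene.

Step 16
Reactants: 21 methyl 2-[(1R,6R)-6-{[tert-butyl(dimethyl)silyl]oxy}-1,3-dimethyl-2-{[(trifluoromethyl)sulfonyl]oxy}cyclohex-2-en-1-yl]acetate
Product: 23 (4aS,5R)-5-{[tert-butyl(dimethyl)silyl]oxy}-4a,8-dimethyl-1,4,4a,5,6,7-hexahydro-3H-isochromen-3-one, via hydroxy ester 22 (not isolated)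
Conditions: Bu3SnCH2OH, Pd(PPh3)4 (5 mol %), LiCl, 1,4-dioxane, 100 °C; then PPTS, toluene, 80 °C
Reagents that add atoms: (tributylstannyl)methanol, CCCC[Sn](CCCC)(CCCC)CO
Why: Stille coupling of the enol triflate with the hydroxymethylstannane installs the future C4 as an allylic alcohol, which lactonises onto the ester arm to a δ-lactone that carries both carbonyl handles and holds the C8a methyl pseudo-axial.

Step 17
Reactants: 23 (4aS,5R)-5-{[tert-butyl(dimethyl)silyl]oxy}-4a,8-dimethyl-1,4,4a,5,6,7-hexahydro-3H-isochromen-3-one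
Product: 24 (4aS,5R)-5-hydroxy-4a,8-dimethyl-1,4,4a,5,6,7-hexahydro-3H-isochromen-3-one
Conditions: HF·pyridine, THF, 0 → 25 °C
Reagents that add atoms: none
Why: Fluoride desilylation under weakly acidic conditions frees the hindered axial alcohol, which is oxidised without storage so that translactonisation onto the neighbouring acyl group does not set in.

Step 18
Reactants: 24 (4aS,5R)-5-hydroxy-4a,8-dimethyl-1,4,4a,5,6,7-hexahydro-3H-isochromen-3-one
Product: 25 (4aS)-4a,8-dimethyl-4,4a,6,7-tetrahydro-1H-isochromene-3,5-dione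
Conditions: Dess–Martin periodinane, NaHCO3, CH2Cl2, 25 °C
Reagents that add atoms: none
Why: Dess–Martin oxidation gives the ketone at the future C8, and the quaternary α-carbon keeps the β,γ-alkene from moving into conjugation.

Step 19
Reactants: 25 (4aS)-4a,8-dimethyl-4,4a,6,7-tetrahydro-1H-isochromene-3,5-dione
Product: 26 (4aS)-4a,8-dimethyl-3-oxo-3,4,4a,7-tetrahydro-1H-isochromen-5-yl trifluoromethanesulfonate
Conditions: Tf2O, 2,6-di-tert-butyl-4-methylpyridine, CH2Cl2, 0 → 25 °C
Reagents that add atoms: triflic anhydride, O=S(=O)(OS(=O)(=O)C(F)(F)F)C(F)(F)F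
Why: O-Triflation of the ketone and loss of the only available α-proton under non-basic conditions gives the enol triflate without deprotonating the lactone CH2.

Step 20
Reactants: 26 (4aS)-4a,8-dimethyl-3-oxo-3,4,4a,7-tetrahydro-1H-isochromen-5-yl trifluoromethanesulfonate
Product: 27 (4aS)-5-bromo-4a,8-dimethyl-1,4,4a,7-tetrahydro-3H-isochromen-3-one
Conditions: Ni(cod)2 (10 mol %), LiBr, DMA–THF, 25 °C
Reagents that add atoms: lithium bromide, [Li+].[Br-]
Why: The nickel-catalysed exchange of enol triflates for halide (oxidative addition to zerovalent nickel, triflate–bromide exchange, reductive elimination) gives the alkenyl bromide at the hindered position under neutral conditions.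

Step 21
Reactants: 27 (4aS)-5-bromo-4a,8-dimethyl-1,4,4a,7-tetrahydro-3H-isochromen-3-one
Product: 28 (4aS,5S)-5-bromo-4a,8-dimethyl-1,4,4a,5,6,7-hexahydro-3H-isochromen-3-one (Br cis to the angular methyl)
Conditions: Mn(dpm)3 (10 mol %), PhSiH3, t-BuOOH, i-PrOH, 22 °C
Reagents that add atoms: none
Why: In this Mukaiyama-type hydrogen-atom-transfer hydrogenation, which leaves C–Br bonds intact, the manganese hydride gives H to the unsubstituted vinyl carbon and the α-bromo radical takes the second H axially on the face anti to the pseudo-axial angular methyl held by the lactone ring, so bromine ends equatorial and cis to that methyl, while the hindered tetrasubstituted alkene should react more slowly.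

**Union and endgame**

Step 22
Reactants: 15 (1S,3R)-3-bromo-1-(iodomethyl)-1,2,2-trimethylcyclopentane; 28 (4aS,5S)-5-bromo-4a,8-dimethyl-1,4,4a,5,6,7-hexahydro-3H-isochromen-3-one
Product: 30 1-[(1R,3R)-3-bromo-1,2,2-trimethylcyclopentyl]-3-[(1S,6S)-6-bromo-2-(hydroxymethyl)-1,3-dimethylcyclohex-2-en-1-yl]propan-2-one, via alkyllithium 29 (not isolated)
Conditions: 15, t-BuLi (2.0 equiv), Et2O–pentane, −78 °C; then cannulated into 28, THF, −78 → −40 °C; aq NH4Cl
Reagents that add atoms: none
Why: Iodine–lithium exchange of the primary neopentyl iodide is far faster at −78 °C than any reaction of t-BuLi with the hindered secondary bromide, and the alkyllithium adds once to the lactone carbonyl because the lithium hemiketal persists until work-up, forming the C2–C3 bond and releasing the allylic alcohol.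

Step 23
Reactants: 30 1-[(1R,3R)-3-bromo-1,2,2-trimethylcyclopentyl]-3-[(1S,6S)-6-bromo-2-(hydroxymethyl)-1,3-dimethylcyclohex-2-en-1-yl]propan-2-one
Product: 31 (5S,6S)-5-bromo-6-{3-[(1R,3R)-3-bromo-1,2,2-trimethylcyclopentyl]-2-oxopropyl}-2,6-dimethylcyclohex-1-ene-1-carbaldehyde
Conditions: Dess–Martin periodinane, NaHCO3, CH2Cl2, 0 → 25 °C
Reagents that add atoms: none
Why: Dess–Martin oxidation of the primary allylic alcohol, drawn from the open form of any cyclic hemiketal, gives the enal that serves as the aldol acceptor.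

Step 24
Reactants: 31 (5S,6S)-5-bromo-6-{3-[(1R,3R)-3-bromo-1,2,2-trimethylcyclopentyl]-2-oxopropyl}-2,6-dimethylcyclohex-1-ene-1-carbaldehyde
Product: 33 (8S,8aS)-8-bromo-3-[(1R,3R)-3-bromo-1,2,2-trimethylcyclopentyl]-5,8a-dimethyl-6,7,8,8a-tetrahydronaphthalen-2(1H)-one, via aldol adduct 32 (not isolated)
Conditions: NaOMe (0.3 equiv), MeOH, 0 → 25 °C
Reagents that add atoms: none
Why: Intramolecular aldol condensation closes ring A in the 6-enolexo mode, since the C3 enolate adds to the aldehyde carbon (C4) whereas the C1 enolate could only form a four-membered ring, and E1cB loss of water from adduct 32 gives the linearly conjugated dienone as the thermodynamic sink under conditions too mild to eliminate the secondary bromides.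

Step 25
Reactants: 33 (8S,8aS)-8-bromo-3-[(1R,3R)-3-bromo-1,2,2-trimethylcyclopentyl]-5,8a-dimethyl-6,7,8,8a-tetrahydronaphthalen-2(1H)-one
Product: 34 (4aR,5S,8S,8aS)-8-bromo-3-[(1R,3R)-3-bromo-1,2,2-trimethylcyclopentyl]-4a,5-epoxy-5,8a-dimethyl-4a,5,6,7,8,8a-hexahydronaphthalen-2(1H)-one (epoxide oxygen anti to the C8a methyl)
Conditions: mCPBA, NaHCO3, CH2Cl2, 0 °C
Reagents that add atoms: 3-chloroperoxybenzoic acid, OOC(=O)c1cccc(Cl)c1
Why: Prilezhaev epoxidation should take the electron-richer tetrasubstituted γ,δ-alkene (C4a=C5) and not the enone alkene, from the face opposite the axial C8a methyl, which fixes the C4a–O configuration.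

Step 26
Reactants: 34 (4aR,5S,8S,8aS)-8-bromo-3-[(1R,3R)-3-bromo-1,2,2-trimethylcyclopentyl]-4a,5-epoxy-5,8a-dimethyl-4a,5,6,7,8,8a-hexahydronaphthalen-2(1H)-one
Product: 35 (4aR,5R,8S,8aS)-8-bromo-3-[(1R,3R)-3-bromo-1,2,2-trimethylcyclopentyl]-4a,5-dihydroxy-5,8a-dimethyl-4a,5,6,7,8,8a-hexahydronaphthalen-2(1H)-one
Conditions: HClO4 (cat.), THF–H2O, 0 → 25 °C
Reagents that add atoms: water, O
Why: Acid-catalysed epoxide hydrolysis should open at C5, the tertiary carbon remote from the electron-poor enone, with inversion in the trans-diaxial (Fürst–Plattner) sense, so the 4a-OH stays anti to the C8a methyl and the 5-OH enters trans to it.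

**Compound list**
1 | 2-methylprop-2-en-1-ol | CC(=C)CO | starting material
2 | tert-butyl[(2-methylprop-2-en-1-yl)oxy]diphenylsilane | CC(=C)CO[Si](c1ccccc1)(c1ccccc1)C(C)(C)C | intermediate
3 | trichloroacetyl chloride | ClC(Cl)(Cl)C(Cl)=O | starting material
4 | dichloroketene | ClC(Cl)=C=O | intermediate (not isolated)
5 | rac-3-({[tert-butyl(diphenyl)silyl]oxy}methyl)-2,2-dichloro-3-methylcyclobutan-1-one | O=C1CC(C)(CO[Si](c2ccccc2)(c2ccccc2)C(C)(C)C)C1(Cl)Cl | intermediate
6 | (1R,3R)-3-({[tert-butyl(diphenyl)silyl]oxy}methyl)-2,2-dichloro-3-methylcyclobutan-1-ol | O[C@@H]1C[C@](C)(CO[Si](c2ccccc2)(c2ccccc2)C(C)(C)C)C1(Cl)Cl | intermediate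
7 | (3R)-3-({[tert-butyl(diphenyl)silyl]oxy}methyl)-2,2-dichloro-3-methylcyclobutan-1-one | O=C1C[C@](C)(CO[Si](c2ccccc2)(c2ccccc2)C(C)(C)C)C1(Cl)Cl | intermediate
8 | diazomethane | C=[N+]=[N-] | starting material
9 | (3R)-3-({[tert-butyl(diphenyl)silyl]oxy}methyl)-2,2-dichloro-3-methylcyclopentan-1-one | O=C1CC[C@](C)(CO[Si](c2ccccc2)(c2ccccc2)C(C)(C)C)C1(Cl)Cl | intermediate
10 | lithium (3S)-3-({[tert-butyl(diphenyl)silyl]oxy}methyl)-2,3-dimethylcyclopent-1-en-1-olate | [Li]OC1=C(C)[C@@](C)(CO[Si](c2ccccc2)(c2ccccc2)C(C)(C)C)CC1 | intermediate (not isolated)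
11 | (3S)-3-({[tert-butyl(diphenyl)silyl]oxy}methyl)-2,2,3-trimethylcyclopentan-1-one | O=C1CC[C@](C)(CO[Si](c2ccccc2)(c2ccccc2)C(C)(C)C)C1(C)C | intermediate
12 | (1S,3S)-3-({[tert-butyl(diphenyl)silyl]oxy}methyl)-2,2,3-trimethylcyclopentan-1-ol | CC1(C)[C@@H](O)CC[C@]1(C)CO[Si](c2ccccc2)(c2ccccc2)C(C)(C)C | intermediate
13 | tert-butyl{[(1S,3R)-3-bromo-1,2,2-trimethylcyclopentyl]methoxy}diphenylsilane | CC1(C)[C@H](Br)CC[C@]1(C)CO[Si](c2ccccc2)(c2ccccc2)C(C)(C)C | intermediate
14 | [(1S,3R)-3-bromo-1,2,2-trimethylcyclopentyl]methanol | CC1(C)[C@H](Br)CC[C@]1(C)CO | intermediate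
15 | (1S,3R)-3-bromo-1-(iodomethyl)-1,2,2-trimethylcyclopentane | CC1(C)[C@H](Br)CC[C@]1(C)CI | intermediate
16 | 2-methylcyclohexane-1,3-dione | CC1C(=O)CCCC1=O | starting material
17 | methyl 2-(1-methyl-2,6-dioxocyclohexyl)acetate | COC(=O)CC1(C)C(=O)CCCC1=O | intermediate
18 | methyl 2-[(1R,2R)-2-hydroxy-1-methyl-6-oxocyclohexyl]acetate | O=C1CCC[C@@H](O)[C@@]1(C)CC(=O)OC | intermediate
19 | methyl 2-[(1R,2R)-2-{[tert-butyl(dimethyl)silyl]oxy}-1-methyl-6-oxocyclohexyl]acetate | O=C1CCC[C@@H](O[Si](C)(C)C(C)(C)C)[C@@]1(C)CC(=O)OC | intermediate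
20 | methyl 2-[(1R,6R)-6-{[tert-butyl(dimethyl)silyl]oxy}-1,3-dimethyl-2-oxocyclohexyl]acetate (C3 epimers) | O=C1C(C)CC[C@@H](O[Si](C)(C)C(C)(C)C)[C@@]1(C)CC(=O)OC | intermediate
21 | methyl 2-[(1R,6R)-6-{[tert-butyl(dimethyl)silyl]oxy}-1,3-dimethyl-2-{[(trifluoromethyl)sulfonyl]oxy}cyclohex-2-en-1-yl]acetate | O=S(=O)(OC1=C(C)CC[C@@H](O[Si](C)(C)C(C)(C)C)[C@@]1(C)CC(=O)OC)C(F)(F)F | intermediate
22 | methyl 2-[(1S,6R)-6-{[tert-butyl(dimethyl)silyl]oxy}-2-(hydroxymethyl)-1,3-dimethylcyclohex-2-en-1-yl]acetate | OCC1=C(C)CC[C@@H](O[Si](C)(C)C(C)(C)C)[C@@]1(C)CC(=O)OC | intermediate (not isolated)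
23 | (4aS,5R)-5-{[tert-butyl(dimethyl)silyl]oxy}-4a,8-dimethyl-1,4,4a,5,6,7-hexahydro-3H-isochromen-3-one | O=C1C[C@]2(C)[C@H](O[Si](C)(C)C(C)(C)C)CCC(C)=C2CO1 | intermediate
24 | (4aS,5R)-5-hydroxy-4a,8-dimethyl-1,4,4a,5,6,7-hexahydro-3H-isochromen-3-one | O=C1C[C@]2(C)[C@H](O)CCC(C)=C2CO1 | intermediate
25 | (4aS)-4a,8-dimethyl-4,4a,6,7-tetrahydro-1H-isochromene-3,5-dione | O=C1C[C@]2(C)C(=O)CCC(C)=C2CO1 | intermediate
26 | (4aS)-4a,8-dimethyl-3-oxo-3,4,4a,7-tetrahydro-1H-isochromen-5-yl trifluoromethanesulfonate | O=C1C[C@]2(C)C(OS(=O)(=O)C(F)(F)F)=CCC(C)=C2CO1 | intermediate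
27 | (4aS)-5-bromo-4a,8-dimethyl-1,4,4a,7-tetrahydro-3H-isochromen-3-one | O=C1C[C@]2(C)C(Br)=CCC(C)=C2CO1 | intermediate
28 | (4aS,5S)-5-bromo-4a,8-dimethyl-1,4,4a,5,6,7-hexahydro-3H-isochromen-3-one | O=C1C[C@]2(C)[C@@H](Br)CCC(C)=C2CO1 | intermediate
29 | {[(1S,3R)-3-bromo-1,2,2-trimethylcyclopentyl]methyl}lithium | CC1(C)[C@H](Br)CC[C@]1(C)C[Li] | intermediate (not isolated)
30 | 1-[(1R,3R)-3-bromo-1,2,2-trimethylcyclopentyl]-3-[(1S,6S)-6-bromo-2-(hydroxymethyl)-1,3-dimethylcyclohex-2-en-1-yl]propan-2-one | CC1(C)[C@H](Br)CC[C@]1(C)CC(=O)C[C@]1(C)[C@@H](Br)CCC(C)=C1CO | intermediate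
31 | (5S,6S)-5-bromo-6-{3-[(1R,3R)-3-bromo-1,2,2-trimethylcyclopentyl]-2-oxopropyl}-2,6-dimethylcyclohex-1-ene-1-carbaldehyde | CC1(C)[C@H](Br)CC[C@]1(C)CC(=O)C[C@]1(C)[C@@H](Br)CCC(C)=C1C=O | intermediate
32 | (8S,8aS)-8-bromo-3-[(1R,3R)-3-bromo-1,2,2-trimethylcyclopentyl]-4-hydroxy-5,8a-dimethyl-3,4,6,7,8,8a-hexahydronaphthalen-2(1H)-one (C3/C4 isomers) | CC1(C)[C@H](Br)CC[C@]1(C)C1C(O)C2=C(C)CC[C@H](Br)[C@@]2(C)CC1=O | intermediate (not isolated)
33 | (8S,8aS)-8-bromo-3-[(1R,3R)-3-bromo-1,2,2-trimethylcyclopentyl]-5,8a-dimethyl-6,7,8,8a-tetrahydronaphthalen-2(1H)-one | CC1(C)[C@H](Br)CC[C@]1(C)C1=CC2=C(C)CC[C@H](Br)[C@@]2(C)CC1=O | intermediate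
34 | (4aR,5S,8S,8aS)-8-bromo-3-[(1R,3R)-3-bromo-1,2,2-trimethylcyclopentyl]-4a,5-epoxy-5,8a-dimethyl-4a,5,6,7,8,8a-hexahydronaphthalen-2(1H)-one | CC1(C)[C@H](Br)CC[C@]1(C)C1=C[C@]23O[C@@]2(C)CC[C@H](Br)[C@@]3(C)CC1=O | intermediate
35 | (4aR,5R,8S,8aS)-8-bromo-3-[(1R,3R)-3-bromo-1,2,2-trimethylcyclopentyl]-4a,5-dihydroxy-5,8a-dimethyl-4a,5,6,7,8,8a-hexahydronaphthalen-2(1H)-one | CC1(C)[C@H](Br)CC[C@]1(C)C1=C[C@]2(O)[C@](C)(O)CC[C@H](Br)[C@@]2(C)CC1=O | target

**Step count**
Total: 26 steps. Longest linear sequence: 16 steps (steps 11–21, then 22–26); the cyclopentane branch is 15 (steps 1–10, then 22–26).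

**Three steps most likely to fail**

Step 8 (invertive bromination at C3'). The alkoxyphosphonium salt sits next to quaternary C2', so ionisation with a 1,2-methyl shift or loss of HBr may outrun the SN2 displacement. The fallback sets out from 11 and comes back at 13 without any substitution at a neopentyl centre. Ketone 11 is converted with KN(SiMe3)2 and PhNTf2 into (4S)-4-({[tert-butyl(diphenyl)silyl]oxy}methyl)-4,5,5-trimethylcyclopent-1-en-1-yl trifluoromethanesulfonate F1. Ni(cod)2 and LiBr then give tert-butyl{[(1S)-3-bromo-1,2,2-trimethylcyclopent-3-en-1-yl]methoxy}diphenylsilane F2. Hydrogen-atom-transfer hydrogenation of F2 (Mn(dpm)3, PhSiH3, t-BuOOH) should deliver the hydrogen at C3' anti to the bulky silyloxymethyl arm; facial bias is expected to be modest, so 13 is separated from its C3' epimer by chromatography.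

Step 21 (hydrogenation of the vinyl bromide). Hydrogen-atom transfer may also reduce the tetrasubstituted ring alkene, attack the doubly allylic CH2, or show poor facial selectivity at the bromine-bearing carbon. The fallback sets out from 24 and comes back at 28, so steps 18–21 are not needed. The axial alcohol 24 is esterified with ClCH2SO2Cl and pyridine to (4aS,5R)-4a,8-dimethyl-3-oxo-3,4,4a,5,6,7-hexahydro-1H-isochromen-5-yl chloromethanesulfonate F3. LiBr in DMF at 50 °C then displaces this leaving group with inversion (axial leaving group, equatorial entry) to give 28; elimination toward the neighbouring CH2 is the expected competitor.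

Step 22 (iodine–lithium exchange and acylation). t-BuLi may attack the secondary bromide, or the hindered alkyllithium may enolise the lactone instead of adding to it. The fallback sets out from 15 and 28 and comes back at 30, using an organozinc that is neither basic nor reactive toward alkyl bromides. Lactone 28 is opened with Me2AlSEt (from AlMe3 and EtSH) to S-ethyl 2-[(1S,6S)-6-bromo-2-(hydroxymethyl)-1,3-dimethylcyclohex-2-en-1-yl]ethanethioate F4, which is silylated at once (Et3SiCl, imidazole) to S-ethyl 2-[(1S,6S)-6-bromo-1,3-dimethyl-2-{[(triethylsilyl)oxy]methyl}cyclohex-2-en-1-yl]ethanethioate F5. Zinc dust and LiCl in THF at 25–40 °C insert into the C–I bond of 15 to give {[(1S,3R)-3-bromo-1,2,2-trimethylcyclopentyl]methyl}zinc iodide F6. Fukuyama coupling of F6 with F5 under PdCl2(PPh3)2 catalysis gives 1-[(1R,3R)-3-bromo-1,2,2-trimethylcyclopentyl]-3-[(1S,6S)-6-bromo-1,3-dimethyl-2-{[(triethylsilyl)oxy]methyl}cyclohex-2-en-1-yl]propan-2-one F7, and AcOH–THF–H2O removes the silyl group to give 30.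

**Further compounds**
F1 | step 8 | (4S)-4-({[tert-butyl(diphenyl)silyl]oxy}methyl)-4,5,5-trimethylcyclopent-1-en-1-yl trifluoromethanesulfonate | CC1(C)C(OS(=O)(=O)C(F)(F)F)=CC[C@]1(C)CO[Si](c2ccccc2)(c2ccccc2)C(C)(C)C
F2 | step 8 | tert-butyl{[(1S)-3-bromo-1,2,2-trimethylcyclopent-3-en-1-yl]methoxy}diphenylsilane | CC1(C)C(Br)=CC[C@]1(C)CO[Si](c2ccccc2)(c2ccccc2)C(C)(C)C
F3 | step 21 | (4aS,5R)-4a,8-dimethyl-3-oxo-3,4,4a,5,6,7-hexahydro-1H-isochromen-5-yl chloromethanesulfonate | O=C1C[C@]2(C)[C@H](OS(=O)(=O)CCl)CCC(C)=C2CO1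
F4 | step 22 | S-ethyl 2-[(1S,6S)-6-bromo-2-(hydroxymethyl)-1,3-dimethylcyclohex-2-en-1-yl]ethanethioate | CCSC(=O)C[C@]1(C)[C@@H](Br)CCC(C)=C1CO
F5 | step 22 | S-ethyl 2-[(1S,6S)-6-bromo-1,3-dimethyl-2-{[(triethylsilyl)oxy]methyl}cyclohex-2-en-1-yl]ethanethioate | CCSC(=O)C[C@]1(C)[C@@H](Br)CCC(C)=C1CO[Si](CC)(CC)CC
F6 | step 22 | {[(1S,3R)-3-bromo-1,2,2-trimethylcyclopentyl]methyl}zinc iodide | CC1(C)[C@H](Br)CC[C@]1(C)C[Zn]I
F7 | step 22 | 1-[(1R,3R)-3-bromo-1,2,2-trimethylcyclopentyl]-3-[(1S,6S)-6-bromo-1,3-dimethyl-2-{[(triethylsilyl)oxy]methyl}cyclohex-2-en-1-yl]propan-2-one | CC1(C)[C@H](Br)CC[C@]1(C)CC(=O)C[C@]1(C)[C@@H](Br)CCC(C)=C1CO[Si](CC)(CC)CC
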